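The runs come from a simulation from invented constants, noise included.

A flat target curve can hide two steps that cancel, so I did not read flatness as a dead flask.

| flask | substrate | free catalyst | temperature | remark | time |
|---|---|---|---|---|---|
| south-east | 0.80 M | 4 mM | 40 °C | the very flask that is asked about, followed so far |  |
| east | 0.80 M | 4 mM | 46 °C | run made earlier |  |
| flask | 0.80 M | 4.0 mM | 40 °C |  | 2.5 d |

- south-east (time / h: target / %, substrate / %): 3.00: 23, 73; 5.00: 34, 57; 8.00: 48, 37; 12.0: 54, 19; 20.0: 57, 3; 40.0: 53, 0
- east (time / h: target / %, substrate / %): 3.00: 33, 55; 5.00: 45, 33; 8.00: 51, 13; 12.0: 56, 7; 20.0: 56, 1; 40.0: 52, 0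

(scatter of a reading: 2 percentage points)

- alder: at 2.5 d raise the temperature by 20 K, then wait 20 h
- elm: at 2.5 d add free catalyst, 50.0% of the amount charged, then wait 20 h
- oak: at 2.5 d take out 90% of the target then present, then wait 20 h
- cedar: change nothing and wait 20 h more

- percentages count the substrate that a species holds: one side product counts as two
- what is taken out of target is counted as made
- steps thought possible: target <-> isomer of the product; substrate + free catalyst -> catalyst intermediate A; substrate + target -> side product; catalyst intermediate A -> catalyst intermediate B; catalyst intermediate B -> free catalyst + target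
- additions bring no volume worth counting

- target, in percent of the substrate first charged, at 2.5 d
- the option that brings most further target ("none" if no option brings more than 2 percentage points) (alder / elm / oak / cedar / none)
- target present, with what was taken out counted in, in percent of the substrate first charged, after alder
- target present, with what was taken out counted in, in percent of the substrate first charged, after cedar

1. First rung: substrate, the limiting reagent. In the south-east run it read 37% at 8.00 h and 3% at 20.0 h. Side product needs substrate, so I expected it to stop with the substrate.

2. Next rung: the loss. Let L be the share in neither target P nor substrate S. I wrote its rate as a·S·P + b·P, with a for side product and b for the forward step to isomer. I replaced the curves by their means over 3.00 h to 8.00 h and 12.0 h to 20.0 h. That gave a = 0.0743 h⁻¹ and b = 0.0211 h⁻¹.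

3. Error check: over the first window, the product of the means was 0.195, and the mean of the products was 0.184. I accepted that.

4. Last rung: at 40.0 h, b·P was 0.0112 h⁻¹, but between 20.0 h and 40.0 h the target readings drifted down 0.00200 h⁻¹, far less than that. So a back step nearly cancelled the forward one.

5. Summing a·S·P over the readings up to 40.0 h gave an estimate of side product of 17.7%, which left an estimate of isomer of 29.3%. That gave 0.553 for the rest ratio ρ, isomer per target at standstill at 40 °C, my reading of the equilibrium constant of that step. I reckoned that the pair relaxes at b(1 + 1/ρ) = 0.0593 h⁻¹.

6. I committed to target near 53% at 2.5 d and after cedar. With the substrate reading at 0% by 40.0 h, I expected nothing from elm. Oak leaves target far below its share of the pool at ratio ρ, so I reckoned a refill of 12 percentage points. The east readings showed no shift I could use for alder. My choice was oak.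

The forecast gave 50%, 42% after alder, 47% after cedar and best none, holding that “the gain is probably under 2 points”, so it parted from my choice.

The flask gave 53.8% at 2.5 d, and the best option was oak, with 12 points. Alder ended at 59.0% and cedar at 53.6%. At 60.0 h it held isomer 24.4%, where ρ on that target gives 29.8%.

    target ⇌ isomer of the product (K = 0.460, k = 4.68 × 10⁻⁴ min⁻¹, Ea = 98.0 kJ mol⁻¹, ΔH = −15.0 kJ mol⁻¹)
    substrate + free catalyst → catalyst intermediate A (k = 0.763 L mol⁻¹ min⁻¹, Ea = 55.0 kJ mol⁻¹)
    substrate + target → side product (k = 0.00100 L mol⁻¹ min⁻¹, Ea = 82.0 kJ mol⁻¹)
    catalyst intermediate A → catalyst intermediate B (k = 0.727 min⁻¹, Ea = 80.0 kJ mol⁻¹)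
    catalyst intermediate B → free catalyst + target (k = 19.7 min⁻¹, Ea = 80.0 kJ mol⁻¹)
    (constants at 40 °C)

In the neighbour charged with 2.0 M of substrate, target stood at 37.5%, ρ gave isomer 20.7%, and that flask held 16.9%.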